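**Strategy.** The target is an α‑ketol: C3(OH)–C4(=O) inside the pyranone ring (O1, C2, C3, C4, C4a, C8a). Disconnecting C2–C3 and reconnecting C2 to C4 gives an isomeric ketol, a 3‑aroyl‑3‑hydroxy‑2,3‑dihydrobenzofuran with ring B on the exocyclic carbonyl. A chelation‑controlled, stereospecific α‑ketol rearrangement moves C2 from the carbinol carbon to the aroyl carbon: the five‑membered O‑heterocycle grows to the chromanone, C4 becomes the ketone and C3 the (R)‑carbinol, in one isomerisation. The step exploits this α‑ketol unit and the gain of conjugation between C4=O and ring A. The precursor arises from a diprenylated α‑aryl enone by asymmetric nucleophilic epoxidation and 5‑exo opening by the ortho phenoxide.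

Key step: step 10

Remark: the metal‑bridged syn‑chelate course of the α‑ketol shift is assumed, under which (S)‑15 gives (R)‑16; the sense of induction in step 9 cannot be predicted for a β‑unsubstituted enone, so the BINOL antipode that gives the (S)‑epoxide is the one to use.

**Step 1**
Reactants: 1 2′,4′‑dihydroxyacetophenone
Product: 2 1‑(2,4‑dihydroxy‑3,5‑diiodophenyl)ethan‑1‑one
Conditions: I2, HIO3, EtOH–H2O, 40 °C
Reagents that add atoms: iodine, II; iodic acid, OI(=O)=O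
Why: Electrophilic aromatic iodination of the resorcinol ring at the two positions ortho/para to the hydroxyl groups, with iodic acid reoxidising iodide so that water is the only co‑product.

**Step 2**
Reactants: 2 1‑(2,4‑dihydroxy‑3,5‑diiodophenyl)ethan‑1‑one
Product: 3 1‑[2‑hydroxy‑3,5‑diiodo‑4‑(methoxymethoxy)phenyl]ethan‑1‑one
Conditions: MOMCl (1.05 equiv), i‑Pr2NEt, CH2Cl2, 0 °C → rt
Reagents that add atoms: chloromethyl methyl ether (MOMCl), COCCl
Why: Selective O‑alkylation (acetal protection) of the more acidic, non‑chelated 4‑OH, while the 2‑OH stays locked in its hydrogen bond to the acetyl group.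

**Step 3**
Reactants: 3 1‑[2‑hydroxy‑3,5‑diiodo‑4‑(methoxymethoxy)phenyl]ethan‑1‑one
Product: 4 1‑[2‑hydroxy‑4‑(methoxymethoxy)‑3,5‑bis(3‑methylbut‑2‑en‑1‑yl)phenyl]ethan‑1‑one
Conditions: prenyl‑SnBu3 (2.5 equiv), Pd(PPh3)4 (10 mol %), DMF, 90 °C
Reagents that add atoms: tributyl(3‑methylbut‑2‑en‑1‑yl)stannane, CCCC[Sn](CCCC)(CCCC)CC=C(C)C
Why: Twofold Stille coupling of the aryl iodides with the allylic stannane places both prenyl groups (linear α‑coupling) at fixed positions before any oxidation step.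

**Step 4**
Reactants: 4 1‑[2‑hydroxy‑4‑(methoxymethoxy)‑3,5‑bis(3‑methylbut‑2‑en‑1‑yl)phenyl]ethan‑1‑one
Product: 5 1‑[4‑(methoxymethoxy)‑3,5‑bis(3‑methylbut‑2‑en‑1‑yl)‑2‑(triisopropylsilyloxy)phenyl]ethan‑1‑one
Conditions: TIPSOTf, 2,6‑lutidine, CH2Cl2, 0 °C → rt
Reagents that add atoms: triisopropylsilyl triflate, CC(C)[Si](C(C)C)(C(C)C)OS(=O)(=O)C(F)(F)F
Why: O‑Silylation of the hindered chelated phenol with a silyl triflate masks the future O1 with a group that cannot undergo enolate acyl transfer and is cleaved by fluoride in the presence of MOM ethers.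

**Step 5**
Reactants: 5 1‑[4‑(methoxymethoxy)‑3,5‑bis(3‑methylbut‑2‑en‑1‑yl)‑2‑(triisopropylsilyloxy)phenyl]ethan‑1‑one
Product: 7 1‑[4‑(methoxymethoxy)‑3,5‑bis(3‑methylbut‑2‑en‑1‑yl)‑2‑(triisopropylsilyloxy)phenyl]ethenyl trifluoromethanesulfonate, via potassium enolate 6 (not isolated)
Conditions: KHMDS, THF, −78 °C; PhNTf2, −78 → 0 °C
Reagents that add atoms: N‑phenylbis(trifluoromethanesulfonimide), FC(F)(F)S(=O)(=O)N(c1ccccc1)S(=O)(=O)C(F)(F)F
Why: Kinetic deprotonation of the methyl ketone at its only enolisable position and O‑triflation of the enolate give the 1‑arylvinyl triflate, the low temperature and the bulky silyl group suppressing O‑to‑O silyl transfer.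

**Step 6**
Reactants: 8 4‑bromobenzene‑1,3‑diol
Product: 9 1‑bromo‑2,4‑bis(methoxymethoxy)benzene
Conditions: MOMCl (2.5 equiv), i‑Pr2NEt, CH2Cl2, 0 °C → rt
Reagents that add atoms: chloromethyl methyl ether (MOMCl), COCCl
Why: Exhaustive O‑alkylation of both phenols as MOM acetals, which tolerate the aryllithium of the next step.

**Step 7**
Reactants: 9 1‑bromo‑2,4‑bis(methoxymethoxy)benzene
Product: 11 tributyl[2,4‑bis(methoxymethoxy)phenyl]stannane, via aryllithium 10 (not isolated)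
Conditions: n‑BuLi, THF, −78 °C; Bu3SnCl, −78 °C → rt
Reagents that add atoms: tributyltin chloride, CCCC[Sn](Cl)(CCCC)CCCC
Why: Bromine–lithium exchange gives an aryllithium stabilised by the ortho MOM ether, which is trapped at tin (transmetalation).

**Step 8**
Reactants: 7 1‑[4‑(methoxymethoxy)‑3,5‑bis(3‑methylbut‑2‑en‑1‑yl)‑2‑(triisopropylsilyloxy)phenyl]ethenyl trifluoromethanesulfonate; 11 tributyl[2,4‑bis(methoxymethoxy)phenyl]stannane
Product: 12 1‑[2,4‑bis(methoxymethoxy)phenyl]‑2‑[4‑(methoxymethoxy)‑3,5‑bis(3‑methylbut‑2‑en‑1‑yl)‑2‑(triisopropylsilyloxy)phenyl]prop‑2‑en‑1‑one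
Conditions: Pd(PPh3)4 (5 mol %), LiCl (3 equiv), CO (1 atm), THF, 55 °C
Reagents that add atoms: carbon monoxide, [C-]#[O+]
Why: Carbonylative Stille coupling (oxidative addition of the vinyl triflate, CO insertion, transmetalation with the aryl stannane) joins both halves and creates the enone carbonyl that becomes C3 of the target.

**Step 9**
Reactants: 12 1‑[2,4‑bis(methoxymethoxy)phenyl]‑2‑[4‑(methoxymethoxy)‑3,5‑bis(3‑methylbut‑2‑en‑1‑yl)‑2‑(triisopropylsilyloxy)phenyl]prop‑2‑en‑1‑one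
Product: 15 (S)‑[2,4‑bis(methoxymethoxy)phenyl][3‑hydroxy‑6‑(methoxymethoxy)‑5,7‑bis(3‑methylbut‑2‑en‑1‑yl)‑2,3‑dihydro‑1‑benzofuran‑3‑yl]methanone, via epoxy ketone 13 (not isolated), via ammonium phenoxide 14 (not isolated)
Conditions: (i) La(Oi‑Pr)3/BINOL/Ph3As=O (1:1:1, 10 mol %), TBHP (decane), 4 Å MS, THF, rt; (ii) filter, TBAF (1.05 equiv), THF, −40 °C, then AcOH
Reagents that add atoms: tert‑butyl hydroperoxide, CC(C)(C)OO
Why: In a catalytic asymmetric Weitz–Scheffer epoxidation the peroxide adds to the CH2 terminus of the only Michael acceptor (prenyl groups are inert to a nucleophilic oxidant) and the BINOL‑bound peroxy enolate closes the oxirane on one face, setting the quaternary carbon by catalyst control, after which fluoride frees the ortho phenoxide, which opens the oxirane at CH2 (5‑exo‑tet) without touching that stereocentre.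

**Step 10**
Reactants: 15 (S)‑[2,4‑bis(methoxymethoxy)phenyl][3‑hydroxy‑6‑(methoxymethoxy)‑5,7‑bis(3‑methylbut‑2‑en‑1‑yl)‑2,3‑dihydro‑1‑benzofuran‑3‑yl]methanone
Product: 16 (R)‑3‑[2,4‑bis(methoxymethoxy)phenyl]‑3‑hydroxy‑7‑(methoxymethoxy)‑6,8‑bis(3‑methylbut‑2‑en‑1‑yl)‑2,3‑dihydro‑4H‑chromen‑4‑one
Conditions: Al(Ot‑Bu)3 (30 mol %), toluene, 80 °C
Reagents that add atoms: none
Why: Aluminium(III) binds the tertiary alkoxide and the aroyl carbonyl of 15 in a five‑membered syn‑periplanar chelate, and the C2–C3 bond of the dihydrofuran (the OCH2 carbon, held perpendicular to the chelate plane) shifts suprafacially to the aroyl carbon while the carbinol carbon turns into the ring‑A‑conjugated C4 ketone (α‑ketol or acyloin rearrangement). The closest known reaction type is the ring‑enlarging α‑ketol rearrangement of 1‑aroylcycloalkanols and of 17‑hydroxy‑20‑keto steroids (D‑homoannulation) with aluminium alkoxides or Ni(II)/Cu(II) chelates. No ring is closed from an open chain: the five‑membered O‑heterocycle is enlarged to the six‑membered pyranone by a 1,2‑carbon shift that inserts the former aroyl carbon between C2 and the former carbinol carbon. The new C3 stereocentre is controlled by the C3 configuration of 15, because the migrating carbon is delivered to the carbonyl face on which it already lies in the chelate, so that (S)‑15 gives (R)‑16; a competing first shift of the ring‑A carbon C3a would give the 4‑aryl‑4‑hydroxychroman‑3‑one ketol, whose ring‑B aryl then migrates within the same chelate geometry to the same enantiomer of 16. The step needs thermodynamic control toward the chroman‑4‑one and no ionisation of the benzylic tertiary C–O bond; release of five‑ring strain, replacement of a twisted hindered aroyl ketone by a planar ketone conjugated with O1 and O7, and the non‑ionising alkoxide medium secure both.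

**Step 11**
Reactants: 16 (R)‑3‑[2,4‑bis(methoxymethoxy)phenyl]‑3‑hydroxy‑7‑(methoxymethoxy)‑6,8‑bis(3‑methylbut‑2‑en‑1‑yl)‑2,3‑dihydro‑4H‑chromen‑4‑one
Product: 17 (R)‑3‑(2,4‑dihydroxyphenyl)‑3,7‑dihydroxy‑6,8‑bis(3‑methylbut‑2‑en‑1‑yl)‑2,3‑dihydro‑4H‑chromen‑4‑one (CNP0211715.1)
Conditions: ZnBr2 (3 equiv), n‑PrSH (6 equiv), CH2Cl2, 0 °C
Reagents that add atoms: none
Why: Lewis‑acid‑assisted transacetalisation moves the three MOM groups to the thiol under non‑protic conditions, which should free the phenols without ionising the tertiary benzylic alcohol or cyclising a prenyl group onto a phenol.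

**Compound list**
1 | 2′,4′‑dihydroxyacetophenone | CC(=O)c1ccc(O)cc1O | starting material
2 | 1‑(2,4‑dihydroxy‑3,5‑diiodophenyl)ethan‑1‑one | CC(=O)c1cc(I)c(O)c(I)c1O | intermediate
3 | 1‑[2‑hydroxy‑3,5‑diiodo‑4‑(methoxymethoxy)phenyl]ethan‑1‑one | CC(=O)c1cc(I)c(OCOC)c(I)c1O | intermediate
4 | 1‑[2‑hydroxy‑4‑(methoxymethoxy)‑3,5‑bis(3‑methylbut‑2‑en‑1‑yl)phenyl]ethan‑1‑one | CC(=O)c1cc(CC=C(C)C)c(OCOC)c(CC=C(C)C)c1O | intermediate
5 | 1‑[4‑(methoxymethoxy)‑3,5‑bis(3‑methylbut‑2‑en‑1‑yl)‑2‑(triisopropylsilyloxy)phenyl]ethan‑1‑one | CC(=O)c1cc(CC=C(C)C)c(OCOC)c(CC=C(C)C)c1O[Si](C(C)C)(C(C)C)C(C)C | intermediate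
6 | potassium enolate of 5 | [K+].[O-]C(=C)c1cc(CC=C(C)C)c(OCOC)c(CC=C(C)C)c1O[Si](C(C)C)(C(C)C)C(C)C | intermediate (not isolated)
7 | 1‑[4‑(methoxymethoxy)‑3,5‑bis(3‑methylbut‑2‑en‑1‑yl)‑2‑(triisopropylsilyloxy)phenyl]ethenyl trifluoromethanesulfonate | C=C(OS(=O)(=O)C(F)(F)F)c1cc(CC=C(C)C)c(OCOC)c(CC=C(C)C)c1O[Si](C(C)C)(C(C)C)C(C)C | intermediate
8 | 4‑bromobenzene‑1,3‑diol | Oc1ccc(Br)c(O)c1 | starting material
9 | 1‑bromo‑2,4‑bis(methoxymethoxy)benzene | COCOc1ccc(Br)c(OCOC)c1 | intermediate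
10 | [2,4‑bis(methoxymethoxy)phenyl]lithium | [Li]c1ccc(OCOC)cc1OCOC | intermediate (not isolated)
11 | tributyl[2,4‑bis(methoxymethoxy)phenyl]stannane | CCCC[Sn](CCCC)(CCCC)c1ccc(OCOC)cc1OCOC | intermediate
12 | 1‑[2,4‑bis(methoxymethoxy)phenyl]‑2‑[4‑(methoxymethoxy)‑3,5‑bis(3‑methylbut‑2‑en‑1‑yl)‑2‑(triisopropylsilyloxy)phenyl]prop‑2‑en‑1‑one | C=C(C(=O)c1ccc(OCOC)cc1OCOC)c1cc(CC=C(C)C)c(OCOC)c(CC=C(C)C)c1O[Si](C(C)C)(C(C)C)C(C)C | intermediate
13 | [2,4‑bis(methoxymethoxy)phenyl]{(2S)‑2‑[4‑(methoxymethoxy)‑3,5‑bis(3‑methylbut‑2‑en‑1‑yl)‑2‑(triisopropylsilyloxy)phenyl]oxiran‑2‑yl}methanone | O=C(c1ccc(OCOC)cc1OCOC)[C@@]1(CO1)c1cc(CC=C(C)C)c(OCOC)c(CC=C(C)C)c1O[Si](C(C)C)(C(C)C)C(C)C | intermediate (not isolated)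
14 | tetrabutylammonium 2‑{(2S)‑2‑[2,4‑bis(methoxymethoxy)benzoyl]oxiran‑2‑yl}‑5‑(methoxymethoxy)‑4,6‑bis(3‑methylbut‑2‑en‑1‑yl)phenolate | O=C(c1ccc(OCOC)cc1OCOC)[C@@]1(CO1)c1cc(CC=C(C)C)c(OCOC)c(CC=C(C)C)c1[O-].CCCC[N+](CCCC)(CCCC)CCCC | intermediate (not isolated)
15 | (S)‑[2,4‑bis(methoxymethoxy)phenyl][3‑hydroxy‑6‑(methoxymethoxy)‑5,7‑bis(3‑methylbut‑2‑en‑1‑yl)‑2,3‑dihydro‑1‑benzofuran‑3‑yl]methanone | O[C@@]1(COc2c(CC=C(C)C)c(OCOC)c(CC=C(C)C)cc21)C(=O)c1ccc(OCOC)cc1OCOC | intermediate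
16 | (R)‑3‑[2,4‑bis(methoxymethoxy)phenyl]‑3‑hydroxy‑7‑(methoxymethoxy)‑6,8‑bis(3‑methylbut‑2‑en‑1‑yl)‑2,3‑dihydro‑4H‑chromen‑4‑one | CC(C)=CCc1cc2c(c(CC=C(C)C)c1OCOC)OC[C@](O)(c1ccc(OCOC)cc1OCOC)C2=O | intermediate
17 | (R)‑3‑(2,4‑dihydroxyphenyl)‑3,7‑dihydroxy‑6,8‑bis(3‑methylbut‑2‑en‑1‑yl)‑2,3‑dihydro‑4H‑chromen‑4‑one | CC(C)=CCc1cc2c(c(CC=C(C)C)c1O)OC[C@](O)(c1ccc(O)cc1O)C2=O | target

**Step count.** Total: 11 steps. Longest linear sequence: 9 steps (1–5, then 8–11).

**Steps most likely to fail**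

Step 10 (key step). The tertiary benzylic C–O bond may ionise and the five‑membered ring may aromatise by dehydration. The isomerisation may also stall at an equilibrium mixture, or part of the material may react through a non‑chelated transition state and lower the enantiomeric purity. The fallback sets out from 15 and changes the order and the activation. The three MOM groups are removed first (ZnBr2, n‑PrSH, CH2Cl2, 0 °C) to give the unprotected iso‑ketol (S)‑(2,4‑dihydroxyphenyl)[3,6‑dihydroxy‑5,7‑bis(3‑methylbut‑2‑en‑1‑yl)‑2,3‑dihydro‑1‑benzofuran‑3‑yl]methanone F1. The ring expansion is then run as the last step on a magnesium template (MgBr2·OEt2, Et3N, THF, 0 °C → rt). The free 2′‑OH activates the aroyl carbonyl by hydrogen bonding and the Mg(II) alkoxide–ketone chelate keeps the syn geometry. This fallback comes back to the route at 17.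

Step 9. Facial control in the ring closure of the peroxy enolate may be poor, because the enone has no β‑substituent to bias the catalyst. The silyl group may also be lost before epoxidation, which would open an oxa‑Michael pathway. The fallback sets out from 12. Luche reduction (NaBH4, CeCl3·7H2O, MeOH, −20 °C) gives racemic 1‑[2,4‑bis(methoxymethoxy)phenyl]‑2‑[4‑(methoxymethoxy)‑3,5‑bis(3‑methylbut‑2‑en‑1‑yl)‑2‑(triisopropylsilyloxy)phenyl]prop‑2‑en‑1‑ol F2. Sharpless kinetic resolution (Ti(Oi‑Pr)4, diisopropyl tartrate of the hand chosen by the Sharpless mnemonic, TBHP 0.6 equiv, 4 Å MS, CH2Cl2, −20 °C) epoxidises only the allylic alcohol and leaves the prenyl groups alone. It should give the erythro epoxy alcohol (R)‑[2,4‑bis(methoxymethoxy)phenyl]{(2S)‑2‑[4‑(methoxymethoxy)‑3,5‑bis(3‑methylbut‑2‑en‑1‑yl)‑2‑(triisopropylsilyloxy)phenyl]oxiran‑2‑yl}methanol F3. The slow enantiomer of the allylic alcohol is reoxidised to 12 with Dess–Martin periodinane and recycled. Dess–Martin oxidation of the epoxy alcohol removes the carbinol stereocentre and gives epoxy ketone 13, where the route is rejoined with the TBAF stage of step 9.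

Step 11. The tertiary α‑keto benzylic alcohol may ionise and dehydrate toward the isoflavone, or a prenyl group may cyclise onto a freed phenol under Lewis acid. The fallback sets out from 16 and replaces acetal cleavage by silyl exchange. TMSOTf/2,2′‑bipyridyl (CH2Cl2, 0 °C) converts aryl MOM ethers into aryl TMS ethers under non‑acidic conditions and silylates the tertiary hydroxyl, giving the tetrakis(trimethylsilyl) ether of the target F4. Mild methanolysis (K2CO3, MeOH, 0 °C) then comes back to the route at 17.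

**Further compounds**
F1 | step 10 | (S)‑(2,4‑dihydroxyphenyl)[3,6‑dihydroxy‑5,7‑bis(3‑methylbut‑2‑en‑1‑yl)‑2,3‑dihydro‑1‑benzofuran‑3‑yl]methanone | O[C@@]1(COc2c(CC=C(C)C)c(O)c(CC=C(C)C)cc21)C(=O)c1ccc(O)cc1O
F2 | step 9 | racemic 1‑[2,4‑bis(methoxymethoxy)phenyl]‑2‑[4‑(methoxymethoxy)‑3,5‑bis(3‑methylbut‑2‑en‑1‑yl)‑2‑(triisopropylsilyloxy)phenyl]prop‑2‑en‑1‑ol | OC(c1ccc(OCOC)cc1OCOC)C(=C)c1cc(CC=C(C)C)c(OCOC)c(CC=C(C)C)c1O[Si](C(C)C)(C(C)C)C(C)C
F3 | step 9 | erythro (R)‑[2,4‑bis(methoxymethoxy)phenyl]{(2S)‑2‑[4‑(methoxymethoxy)‑3,5‑bis(3‑methylbut‑2‑en‑1‑yl)‑2‑(triisopropylsilyloxy)phenyl]oxiran‑2‑yl}methanol | O[C@H](c1ccc(OCOC)cc1OCOC)[C@@]1(CO1)c1cc(CC=C(C)C)c(OCOC)c(CC=C(C)C)c1O[Si](C(C)C)(C(C)C)C(C)C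
F4 | step 11 | (R)‑3‑[2,4‑bis(trimethylsilyloxy)phenyl]‑3,7‑bis(trimethylsilyloxy)‑6,8‑bis(3‑methylbut‑2‑en‑1‑yl)‑2,3‑dihydro‑4H‑chromen‑4‑one | CC(C)=CCc1cc2c(c(CC=C(C)C)c1O[Si](C)(C)C)OC[C@](O[Si](C)(C)C)(c1ccc(O[Si](C)(C)C)cc1O[Si](C)(C)C)C2=O
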